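As time runs in the spring run, Xp stands at 34.8 mM after 39 min and 35.5 mM after 56 min, yet 64.5 mM of Xa and 214 mM of Xb are still in the flask.

common to all: Xc 1.00 mM
- spring: Xa 100 mM; Xb 250 mM
- dawn: Xa 60.0 mM; Xb 210 mM
- dusk: Xa 50.0 mM; Xb 250 mM
- noon: Xa 250 mM; Xb 620 mM; time 56 min

| run | time / min | [Xp] / mM |
|---|---|---|
| spring run | 4.3 | 10.1 |
| spring run | 13 | 23.3 |
| spring run | 25 | 31.3 |
| spring run | 39 | 34.8 |
| spring run | 56 | 35.5 |
| dawn run | 4.3 | 7.0 |
| dawn run | 13 | 16.8 |
| dawn run | 25 | 21.7 |
| dawn run | 39 | 26.0 |
| dawn run | 56 | 29.0 |
| dusk run | 4.3 | 6.7 |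
| dusk run | 13 | 14.6 |
| dusk run | 25 | 21.7 |
| dusk run | 39 | 26.9 |
| dusk run | 56 | 29.5 |

(readings scatter by 0.5 mM)

* apparent order in [Xa] of the starting rate, round the charge of the spring run (the rate where two percent of its Xa have turned into Xp) (one fixed amount of Xp, the same in the runs compared)
* apparent order in [Xb] of the starting rate, round the charge of the spring run (the rate where two percent of its Xa have turned into Xp)
* Xp in the noon run at 56 min, as a share of the Xa charged

- Overall: Xa + Xb -> Xp, with Xc as catalyst.
- Constant volume, constant temperature.
- Bound and free are read together.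
- An order is taken over about fifteen percent of the charge, up and down.

I ask first what the end state is. The dusk run, with half the Xa of spring, already holds 29.5 mM of Xp at 56 min, so I read the stop as a catalyst wearing out, not as a shortage of Xa. From its last reading I take the ration of the spring run as 35.5: the Xp made per Xc charged before the catalyst stops working, its turnover number.

Suppose Xa feeds turnover and wear alike. It then cancels from the ration, and Xb remains as the lever. Noon has the Xc of spring and 2.48 times its Xb, so a ration in step with Xb gives 88.0 mM, or 35.2 % of the noon Xa. I take 56 min as long enough, since the spring readings rise by 0.700 mM between 39 min and 56 min.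

The weak link is that proportion to Xb. The ration should follow the power of Xb in the rate, so I go to the first readings. Spring over dusk gives an Xa power of 0.592, and dawn over dusk then gives an Xb power of 0.368. That is a rough reading, given the scatter. It puts noon at 49.6 mM, or 19.8 %. I commit to the middle of the two, 27.5 %.

The forecast gives 0.85 in Xa, 1 in Xb and 31 % for noon, because “the cap seems to scale with Xb”; its noon figure is higher than mine.

The flask gives 0.74 in Xa, 0.64 in Xb and 26.1 % for noon.

    Xc + Xa ⇌ Xc.Xa, settled at all times (2.450 M⁻¹)
    Xc.Xa + Xb ⇌ Xc.Xa.Xb, settled at all times (4.600 M⁻¹)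
    Xc.Xa.Xb → Xp + Xc (32.76 min⁻¹)
    2 Xb ⇌ Xb2, settled at all times (4.550 M⁻¹)
    Xc + Xa → X + Xa (1.158 M⁻¹ min⁻¹)

The run without the turning of Xc into X proves the main reason: noon then reaches 92.6 % against 26.1 %. Noon's Xp per Xc at 56 min is 65.2, which, set against the ration read in spring, comes to a power of Xb of 0.670, beside the 0.64 of the starting rate. That order puts the ration of the dawn run at 31.8, above the 30.0 Xp per Xc that half its Xa needs, and the dawn run reaches that amount at 69.4 min.

Readings and results were computed with made-up constants; noise was put on by code.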